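## Retrosynthetic overview

1. Isochromene numbering is used throughout, also for open precursors (O2, C1, C3, C4, C4a, C5, C6, C7, C8, C8a). The target is the C7 octanoate of ketol 12, so the last step is an O-acylation.
2. Key disconnection C7–C8: the α-ketol C8(=O)–C7(OH)(CH3) in the carbocycle is a benzoin retron. Opening it gives the achiral aldehyde–dione 11, so ring closure and the only stereocentre come from one carbene-catalysed step.
3. Enabling feature: the 4-ylidene-4H-pyran ring (O2, C1, C8a, C4a, C4, C3) carries the C8 formyl group on C8a and the chain C5–C6(=O)–C7(=O)CH3 on C4a, a 1,6-relationship. Its push–pull C4a=C5 bond can rotate, so both alkene isomers can reach the closing geometry.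
4. 11 comes from γ-pyrone 7 by acetylide addition, Meyer–Schuster rearrangement and oxidation of the side-chain carbinol.
5. Ring order: pyran ring first (acylketene/enol ether hetero-Diels–Alder, step 2), carbocycle C4a–C5–C6–C7–C8–C8a last (step 5).

Key step: step 5

The enantiopure triazolium salt is needed in step 5. The sense of induction on this substrate is not known in advance; both antipodes are commercial and the one that gives (7R)-12 is used.

## Route

Step 1
Reactants: 1 Meldrum's acid (2,2-dimethyl-1,3-dioxane-4,6-dione); 2 octanoyl chloride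
Product: 3 5-(1-hydroxyoctylidene)-2,2-dimethyl-1,3-dioxane-4,6-dione
Conditions: pyridine (2 equiv), CH2Cl2, 0 °C → rt
Reagents that add atoms: none
Why: C-acylation of Meldrum's acid by an acid chloride gives the enolised acyl Meldrum's acid, a storable acylketene precursor.

Step 2
Reactants: 3 5-(1-hydroxyoctylidene)-2,2-dimethyl-1,3-dioxane-4,6-dione; 4 (E)-1,3,3-trimethoxyprop-1-ene
Product: 7 3-(dimethoxymethyl)-6-heptyl-4H-pyran-4-one, via heptanoylketene 5 (not isolated), via 2-methoxy-2,3-dihydro-4H-pyran-4-one adduct 6 (not isolated)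
Conditions: 4 (3 equiv), toluene, 95 °C; then PPTS (cat.), 4 Å MS, 60 °C
Reagents that add atoms: none
Why: Thermolysis of 3 releases the acylketene, which undergoes an inverse-demand hetero-Diels–Alder reaction with the enol ether (ketene carbon to the nucleophilic β-carbon), and acid-catalysed loss of methanol from the adduct gives the γ-pyrone, the thermodynamic sink, with the formyl group still masked as its acetal.

Step 3
Reactants: 7 3-(dimethoxymethyl)-6-heptyl-4H-pyran-4-one; 8 but-3-yn-2-ol (racemic)
Product: 10 6-heptyl-4-(3-hydroxy-2-oxobutylidene)-4H-pyran-3-carbaldehyde (E/Z mixture, racemic), via alkynyl pyranol 9 (not isolated)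
Conditions: 8, n-BuLi (2 equiv per 8), THF, −78 → 0 °C; then 7, −78 → −20 °C; then 1 M aq HCl, THF, 0 °C → rt
Reagents that add atoms: water, O
Why: 1,2-Addition of the lithium acetylide to the pyranone carbonyl gives a tertiary propargylic alcohol that ionises in aqueous acid to a 4-alkynylpyrylium ion; water adds at the remote alkyne carbon (Meyer–Schuster rearrangement) to give the 4-(acylmethylene)-4H-pyran, the same acid unmasks the aldehyde, and the racemic side-chain carbinol is removed in step 4.

Step 4
Reactants: 10 6-heptyl-4-(3-hydroxy-2-oxobutylidene)-4H-pyran-3-carbaldehyde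
Product: 11 4-(2,3-dioxobutylidene)-6-heptyl-4H-pyran-3-carbaldehyde (E/Z mixture)
Conditions: Dess–Martin periodinane (1.3 equiv), CH2Cl2, 0 °C → rt; used directly in step 5
Reagents that add atoms: none
Why: Dess–Martin oxidation converts the secondary α-hydroxy ketone into the 1,2-dione under non-aqueous conditions that should leave the aldehyde and the push–pull alkene untouched.

Step 5
Reactants: 11 4-(2,3-dioxobutylidene)-6-heptyl-4H-pyran-3-carbaldehyde
Product: 12 (7R)-3-heptyl-7-hydroxy-7-methyl-6H-isochromene-6,8(7H)-dione
Conditions: cis-2-(pentafluorophenyl)-5a,10b-dihydro-4H,6H-indeno[2,1-b][1,2,4]triazolo[4,3-d][1,4]oxazin-2-ium tetrafluoroborate (10 mol %, the enantiomer that delivers (7R)-12), Et3N (20 mol %), toluene, rt, Ar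
Reagents that add atoms: none
Why: The free carbene adds to the C8 aldehyde and the resulting Breslow intermediate (an acyl-anion equivalent at C8) attacks the C7 methyl ketone of the dione, after which proton transfer and loss of the carbene give the C8 ketone and the C7 tertiary alcohol. The closest known reaction type is the enantioselective intramolecular crossed aldehyde–ketone benzoin reaction with aminoindanol-derived triazolium salts, which gives six-membered cyclic tertiary α-ketols. The carbocycle C4a–C5–C6–C7–C8–C8a is closed by a 6-exo-trig attack of C8 on the C7 carbonyl, forming the C7–C8 bond. The C7 stereocentre is set by the catalyst alone: the indane wall of the azolium-bound enol shields one face of the ketone, whose two flanks (CH3 and the C6 acyl group) differ clearly in size. Chemoselectivity for C7 over C6 follows from ring size (attack at C6 would give a five-membered ring) and from C6 being a deactivated vinylogous ester carbonyl, and the homoenolate position C1 cannot reach C7 across the pyran ring. Only the isomer with C6 cis to C8a about C4a=C5 (Z) can close, and the push–pull C4a=C5 bond (pyrylium-enolate resonance form) should rotate fast enough for the whole E/Z mixture to funnel into the one product.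

Step 6
Reactants: 12 (7R)-3-heptyl-7-hydroxy-7-methyl-6H-isochromene-6,8(7H)-dione; 2 octanoyl chloride
Product: 13 (7R)-3-heptyl-7-methyl-6,8-dioxo-7,8-dihydro-6H-isochromen-7-yl octanoate (CNP0155255.1)
Conditions: Et3N (2 equiv), DMAP (0.2 equiv), CH2Cl2, 0 °C → rt
Reagents that add atoms: none
Why: DMAP-catalysed acylation (nucleophilic catalysis via the acylpyridinium ion) esterifies the tertiary α-ketol without breaking any bond to C7, so the configuration is retained.

## Compound list

1 | Meldrum's acid (2,2-dimethyl-1,3-dioxane-4,6-dione) | CC1(C)OC(=O)CC(=O)O1 | starting material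
2 | octanoyl chloride | CCCCCCCC(=O)Cl | starting material
3 | 5-(1-hydroxyoctylidene)-2,2-dimethyl-1,3-dioxane-4,6-dione | CCCCCCCC(O)=C1C(=O)OC(C)(C)OC1=O | intermediate
4 | (E)-1,3,3-trimethoxyprop-1-ene | CO/C=C/C(OC)OC | starting material
5 | heptanoylketene (3-oxodec-1-en-1-one) | CCCCCCCC(=O)C=C=O | intermediate (not isolated)
6 | 3-(dimethoxymethyl)-6-heptyl-2-methoxy-2,3-dihydro-4H-pyran-4-one (diastereomer mixture, racemic) | CCCCCCCC1=CC(=O)C(C(OC)OC)C(OC)O1 | intermediate (not isolated)
7 | 3-(dimethoxymethyl)-6-heptyl-4H-pyran-4-one | CCCCCCCC1=CC(=O)C(C(OC)OC)=CO1 | intermediate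
8 | but-3-yn-2-ol (racemic) | CC(O)C#C | starting material
9 | 3-(dimethoxymethyl)-6-heptyl-4-(3-hydroxybut-1-yn-1-yl)-4H-pyran-4-ol (diastereomer mixture, racemic) | CCCCCCCC1=CC(O)(C#CC(C)O)C(C(OC)OC)=CO1 | intermediate (not isolated)
10 | 6-heptyl-4-(3-hydroxy-2-oxobutylidene)-4H-pyran-3-carbaldehyde (E/Z mixture, racemic) | CCCCCCCC1=CC(=CC(=O)C(C)O)C(C=O)=CO1 | intermediate
11 | 4-(2,3-dioxobutylidene)-6-heptyl-4H-pyran-3-carbaldehyde (E/Z mixture) | CCCCCCCC1=CC(=CC(=O)C(C)=O)C(C=O)=CO1 | intermediate
12 | (7R)-3-heptyl-7-hydroxy-7-methyl-6H-isochromene-6,8(7H)-dione | O[C@]1(C)C(=O)C=C2C=C(CCCCCCC)OC=C2C1=O | intermediate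
13 | (7R)-3-heptyl-7-methyl-6,8-dioxo-7,8-dihydro-6H-isochromen-7-yl octanoate | CCCCCCCC(=O)O[C@]1(C)C(=O)C=C2C=C(CCCCCCC)OC=C2C1=O | target

## Step count and risks

Total step count: 6. Longest linear sequence: 6 steps (1 → 13).

**Step 5 (key step).** Breslow-intermediate formation from the electron-rich, conjugated (vinylogous formate) aldehyde may be slow. The carbene may instead add to the dione or to C1 with opening of the pyran ring, and face selection at the C7 ketone may be insufficient. Fallback from 10, back at 12: the C7–C8 bond is made with the opposite polarity and without an umpolung catalyst. Compound 10 is treated with base (DBU, THF; LiHMDS at −78 °C if needed) so that the enediolate of the α-hydroxy ketone adds through C7 to the C8 aldehyde (intramolecular aldol addition). This should give 3-heptyl-7,8-dihydroxy-7-methyl-7,8-dihydro-6H-isochromen-6-one F1. The allylic C8 carbinol is then oxidised with MnO2 (CH2Cl2) to racemic 3-heptyl-7-hydroxy-7-methyl-6H-isochromene-6,8(7H)-dione F2. Preparative chromatography on a chiral stationary phase returns 12, which is acylated as in step 6.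

**Step 3.** The acetylide may deprotonate the vinylogous α-CH2 of the heptyl chain or add in conjugate fashion at the unsubstituted ring position instead of at the carbonyl. The alkynylpyrylium ion may also be hydrated at a ring carbon with ring opening. Fallback from 7, back at 11: the ylidene is built by sulfide contraction instead of carbonyl addition, and the oxidation of step 4 is no longer needed. Thionation of 7 (Lawesson's reagent, toluene, 80 °C) should give 3-(dimethoxymethyl)-6-heptyl-4H-pyran-4-thione F3. S-Alkylation with commercial 1-bromobutane-2,3-dione (acetone, rt) gives 3-(dimethoxymethyl)-4-[(2,3-dioxobutyl)sulfanyl]-6-heptylpyrylium bromide F4. Et3N and PPh3 (CH2Cl2) then induce episulfide formation and sulfur extrusion (Eschenmoser sulfide contraction) to 1-[3-(dimethoxymethyl)-6-heptyl-4H-pyran-4-ylidene]butane-2,3-dione F5. Dilute aqueous HCl in THF unmasks the aldehyde to give 11.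

**Step 2.** The β-substituted, inductively deactivated enol ether may react too slowly, so that the acylketene dimerises or is trapped by the released acetone or methanol. The acetal may also be scrambled during aromatisation. Fallback from 2, back at 7: the pyranone is built by Claisen acylation and the formyl group is reached by functional-group change.
- Commercial ethyl 2-[(dimethylamino)methylidene]-3-oxobutanoate is deprotonated at its methyl group (LiHMDS, THF, −78 °C) and acylated with 2 to give ethyl 2-[(dimethylamino)methylidene]-3,5-dioxododecanoate F6.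
- Aqueous HCl closes the ring with loss of dimethylamine to ethyl 6-heptyl-4-oxo-4H-pyran-3-carboxylate F7.
- Acid hydrolysis (6 M HCl, AcOH, 90 °C) gives 6-heptyl-4-oxo-4H-pyran-3-carboxylic acid F8.
- Oxalyl chloride (cat. DMF, CH2Cl2) gives 6-heptyl-4-oxo-4H-pyran-3-carbonyl chloride F9.
- LiAlH(OtBu)3 (THF, −78 °C) reduces it to 6-heptyl-4-oxo-4H-pyran-3-carbaldehyde F10.
- Trimethyl orthoformate, MeOH and cat. TsOH give 7.

Further compounds
F1 | step 5 | 3-heptyl-7,8-dihydroxy-7-methyl-7,8-dihydro-6H-isochromen-6-one (diastereomer mixture, racemic) | CCCCCCCC1=CC2=CC(=O)C(C)(O)C(O)C2=CO1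
F2 | step 5 | racemic 3-heptyl-7-hydroxy-7-methyl-6H-isochromene-6,8(7H)-dione | CC1(O)C(=O)C=C2C=C(CCCCCCC)OC=C2C1=O
F3 | step 3 | 3-(dimethoxymethyl)-6-heptyl-4H-pyran-4-thione | CCCCCCCC1=CC(=S)C(C(OC)OC)=CO1
F4 | step 3 | 3-(dimethoxymethyl)-4-[(2,3-dioxobutyl)sulfanyl]-6-heptylpyrylium bromide | CCCCCCCc1cc(SCC(=O)C(C)=O)c(C(OC)OC)c[o+]1.[Br-]
F5 | step 3 | 1-[3-(dimethoxymethyl)-6-heptyl-4H-pyran-4-ylidene]butane-2,3-dione | CCCCCCCC1=CC(=CC(=O)C(C)=O)C(C(OC)OC)=CO1
F6 | step 2 | ethyl 2-[(dimethylamino)methylidene]-3,5-dioxododecanoate | CCCCCCCC(=O)CC(=O)C(=CN(C)C)C(=O)OCC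
F7 | step 2 | ethyl 6-heptyl-4-oxo-4H-pyran-3-carboxylate | CCCCCCCC1=CC(=O)C(C(=O)OCC)=CO1
F8 | step 2 | 6-heptyl-4-oxo-4H-pyran-3-carboxylic acid | CCCCCCCC1=CC(=O)C(C(=O)O)=CO1
F9 | step 2 | 6-heptyl-4-oxo-4H-pyran-3-carbonyl chloride | CCCCCCCC1=CC(=O)C(C(Cl)=O)=CO1
F10 | step 2 | 6-heptyl-4-oxo-4H-pyran-3-carbaldehyde | CCCCCCCC1=CC(=O)C(C=O)=CO1
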